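The readings stem from a simulated flask for substances that don't exist, and the scatter is random.

**The product's ceiling.** The product L is what I follow: how much c(L) stands at the end as the charge of J rises while D stays fixed.

| flask | J | D | remark | time |
|---|---|---|---|---|
| theta | 0.045 M | 5 µM | run made earlier |  |
| epsilon | 0.70 M | 5 µM | run made earlier |  |
| spring | 0.050 M | 5.0 µM |  | 2.5 d |
| noon | 0.10 M | 5.0 µM |  | 2.5 d |
| autumn | 0.20 M | 5.0 µM |  | 2.5 d |
| winter | 0.40 M | 5.0 µM |  | 2.5 d |
| dawn | 0.80 M | 5.0 µM |  | 2.5 d |

| theta: time / d | theta: L / % | epsilon: time / d | epsilon: L / % |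
|---|---|---|---|
| 0.417 | 91 | 0.208 | 2 |
| 0.833 | 96 | 0.333 | 1 |
| 1.25 | 97 | 0.500 | 4 |
| 1.67 | 96 | 0.833 | 2 |
| 2.00 | 98 | 1.67 | 3 |
| 2.50 | 99 | 2.50 | 4 |

(each reading ± 1.5 percentage points)

* [L] at the end for spring, noon, autumn, winter, dawn, in this order
* how that number moves from the first to the last of them (rises all the way / hardly changes / falls all the way / falls, then rises / rises, then falls)

- "hardly changes" means that all values lie within two and a half points (for a concentration: within two and a half percent of the largest)

**Two runs.** The last reading of theta gives 0.0445 M of L. Epsilon lies flat from its first reading, at a mean of 2.67% of its charge, give or take 0.61 percentage points, which is 0.0187 M. Epsilon stops at less L than theta holds, so I do not take L to be what stops it. I therefore assume that each bit of L made costs D in proportion to c(J) at that moment.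

**The budget.** If so, the area under c(J) plotted against c(L) is a fixed sum when D stops working. I take J to fall by what L gains, so the plot is a straight line and the area a trapezoid: charge times c(L), minus c(L) squared over 2. Epsilon reads 0.0129 M^2. This poison budget B, the area a fixed charge of D can pay for, is my carried quantity, and it is a reading with the scatter of that mean.

**The curve.** In this reckoning a charge converts fully if its whole trapezoid, charge squared over 2, fits in B. So the curve starts with slope one, through spring and through noon, whose trapezoid of 0.00500 M^2 is smaller than B. The knee stands at the root of 2B, 0.161 M, above noon's charge and below autumn's. Beyond it, c(L) is the charge minus the root of charge squared minus 2B. That gives 0.0808 M for autumn, 0.0336 M for winter and 0.0163 M for dawn, and the curve falls towards B divided by the charge.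

**The forecast.** The forecast says: “High J must be killing or locking up D, giving a finite turnover capacity that shrinks as J rises.” It takes a budget of 0.014 and gives 0.049 M, 0.097 M, 0.09 M, 0.037 M and 0.018 M, with the shape rises, then falls. My autumn value lies below its own.

**The flask.** The flask gives 0.0491 M, 0.0981 M, 0.0538 M, 0.0240 M and 0.0117 M: rises, then falls.

    J + D → L + D, rate k1*[J]^2.5*[D]/(1 + ([J]/Kh1)^2.5) (12.8 mM, k = 33300 M⁻²·⁵ s⁻¹)
    J + D → Z (k = 1.20 M⁻¹ h⁻¹)
    2 J → E (k = 0.00364 M⁻¹ h⁻¹)

**Two areas.** Dawn's trapezoid comes to 0.00929 M^2 and winter's to 0.00931 M^2, beside the 0.0129 M^2 that I read from epsilon. The root of 2 times dawn's area is 0.136 M, and the row turns at 0.13 M. In spring, half of the turnover into L up to the end is done by 0.106 d, sooner than the 0.48 d half-life of D by the step into Z alone at the concentrations as charged. At 0.750 d, Z is 20.2% of the catalyst in spring and >99.9% in dawn.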